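The depside is disconnected inside ring A and not at its hindered aryl ester: the ring A bonds C1–C2 and C5–C6 are formed last. Ring A bears the ester carbon at C1, oxygen at C2 and C4 and a pentyl chain at C6, the pattern that a 1,1,3-trioxygenated butadiene leaves when it adds across the triple bond of an oct-2-ynoate. The dienophile is therefore the unhindered oct-2-ynoate of the ring B phenol, which carries its acid as a benzyl ester. One cycloaddition and aromatization builds ring A, fully substituted, with the depside ester already in place; O-methylation and hydrogenolysis then finish.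

Key step: step 9

Assumption: the ketene acetal double bond of the diene is drawn Z (silyloxy group cis to C3), as expected from the s-cis enoate; either isomer would serve, because that carbon becomes aromatic C2 of ring A.

Route

Step 1
Reactants: 1 olivetol
Product: 3 olivetolic acid, via magnesium chelate 2 (not isolated)
Conditions: MeOMgOCO2Me (2 M in DMF, excess), 120 °C; then cold 1 M HCl
Reagents that add atoms: methoxymagnesium methyl carbonate, CO[Mg]OC(=O)OC
Why: Kolbe–Schmitt-type ortho-carboxylation through a magnesium chelate should place the carboxyl group at the most nucleophilic ring position (ortho to one hydroxyl, para to the other, next to the pentyl chain), and cold acidification of the chelated salicylate 2 should release 3 without decarboxylation.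

Step 2
Reactants: 3 olivetolic acid
Product: 4 benzyl 2,4-dihydroxy-6-pentylbenzoate
Conditions: BnBr (1.05 equiv), KHCO3, DMF, rt
Reagents that add atoms: benzyl bromide, BrCc1ccccc1
Why: KHCO3 deprotonates only the carboxylic acid, so SN2 alkylation of the carboxylate by benzyl bromide (carboxylate O-alkylation) should give the benzyl ester and leave both phenols free.

Step 3
Reactants: 4 benzyl 2,4-dihydroxy-6-pentylbenzoate
Product: 5 benzyl 2-hydroxy-6-pentyl-4-(prop-2-en-1-yloxy)benzoate
Conditions: allyl bromide (1.05 equiv), K2CO3, acetone, rt → 50 °C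
Reagents that add atoms: allyl bromide, C=CCBr
Why: Williamson ether synthesis with one equivalent of allyl bromide should alkylate only the more acidic, unhindered C4 phenol, because the C2 phenol is held in a hydrogen bond to the ester carbonyl.

Step 4
Reactants: 5 benzyl 2-hydroxy-6-pentyl-4-(prop-2-en-1-yloxy)benzoate
Product: 6 benzyl 2-methoxy-6-pentyl-4-(prop-2-en-1-yloxy)benzoate
Conditions: MeI (excess), K2CO3, DMF, 50 °C
Reagents that add atoms: iodomethane, CI
Why: With the C4 oxygen masked, forcing Williamson methylation (excess MeI, dipolar aprotic solvent, warming) should alkylate the chelated C2 phenol, while the allyl ether and the hindered benzyl ester are inert.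

Step 5
Reactants: 6 benzyl 2-methoxy-6-pentyl-4-(prop-2-en-1-yloxy)benzoate
Product: 7 benzyl 4-hydroxy-2-methoxy-6-pentylbenzoate
Conditions: Pd(PPh3)4 (3 mol %), morpholine, THF, rt
Reagents that add atoms: none
Why: Tsuji–Trost deallylation, in which zerovalent palladium ionizes the aryl allyl ether to a π-allyl complex and a phenoxide stabilised by the para ester, morpholine traps the allyl group, and the benzyl ester (cleaved only under hydrogen) is untouched.

Step 6
Reactants: 7 benzyl 4-hydroxy-2-methoxy-6-pentylbenzoate; 8 oct-2-ynoic acid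
Product: 9 benzyl 2-methoxy-4-(oct-2-ynoyloxy)-6-pentylbenzoate
Conditions: DCC, DMAP (5 mol %), CH2Cl2, 0 °C → rt
Reagents that add atoms: none
Why: Steglich esterification of the unhindered alkynoic acid with the single free phenol should proceed at low temperature with only catalytic DMAP, which limits conjugate addition of the amine to the ynoate.

Step 7
Reactants: 10 methyl acetoacetate
Product: 11 methyl (2E)-3-methoxybut-2-enoate
Conditions: HC(OMe)3, H2SO4 (cat.), rt; distil
Reagents that add atoms: trimethyl orthoformate, COC(OC)OC
Why: Acid-catalysed ketalization of the ketone by the orthoester followed by loss of methanol (enol ether formation) should give the conjugated E enol ether, the thermodynamically preferred isomer.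

Step 8
Reactants: 11 methyl (2E)-3-methoxybut-2-enoate
Product: 13 (1Z)-1,3-dimethoxy-1-(trimethylsilyloxy)buta-1,3-diene, via lithium dienolate 12 (not isolated)
Conditions: LiN(iPr)2, THF, −78 °C; then Me3SiCl, −78 °C → rt; distil
Reagents that add atoms: chlorotrimethylsilane, C[Si](C)(C)Cl
Why: Kinetic γ-deprotonation of the vinylogous ester gives the lithium dienolate, which the oxophilic silyl chloride traps on oxygen (O-silylation of an ester enolate) to give the vinylketene silyl acetal; its double-bond geometry is of no consequence later.

Step 9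
Reactants: 9 benzyl 2-methoxy-4-(oct-2-ynoyloxy)-6-pentylbenzoate; 13 (1Z)-1,3-dimethoxy-1-(trimethylsilyloxy)buta-1,3-diene
Product: 16 benzyl 4-[(2-hydroxy-4-methoxy-6-pentylbenzoyl)oxy]-2-methoxy-6-pentylbenzoate, via cycloadduct 14 (not isolated), via aryl silyl ether 15 (not isolated)
Conditions: 13 (3 equiv), xylene, 130 °C, sealed tube, moisture excluded; then 1 M HCl, THF, rt
Reagents that add atoms: none
Why: The electron-rich vinylketene acetal 13 adds to the electron-poor triple bond of 9 in a thermal [4+2] cycloaddition (concerted but strongly asynchronous, or in the limit a Michael addition followed by Claisen-type closure) to give the cyclohexa-1,4-diene 14, whose mixed ketal carbon ionizes and loses methanol to the aryl silyl ether 15, which the acidic work-up desilylates to the chelated salicylate 16. The closest known reaction type is the Diels–Alder benzannulation of 1-alkoxy-1-silyloxy-3-alkoxybutadienes with acetylenic esters, which gives 2-hydroxy-4-alkoxybenzoates. Ring A closes as a six-membered carbocycle by intermolecular [4+2] annulation that forms C5–C6 and C1–C2 (in the stepwise limit the second bond is a 6-exo-trig attack of the allenolate α-carbon on the oxocarbenium carbon). No stereocentre survives, since the single ketal stereocentre of 14 is racemic and is erased on aromatization. The step needs regioselectivity (diene CH2 terminus to the pentyl-bearing β-carbon, ketene acetal carbon to the α-carbon) and chemoselectivity for conjugate addition over acyl attack; the first follows from the matched polarization of the donor-substituted diene terminus and the acceptor-substituted alkyne, the second from the absence of a Lewis acid and the soft carbon nucleophile, while the hindered benzyl ester on ring B cannot compete. Should 14 lose trimethylsilanol instead of methanol, the product is 17 itself, so both branches converge after step 10.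

Step 10
Reactants: 16 benzyl 4-[(2-hydroxy-4-methoxy-6-pentylbenzoyl)oxy]-2-methoxy-6-pentylbenzoate
Product: 17 benzyl 4-[(2,4-dimethoxy-6-pentylbenzoyl)oxy]-2-methoxy-6-pentylbenzoate
Conditions: MeI (10 equiv), K2CO3, acetone, 50 °C
Reagents that add atoms: iodomethane, CI
Why: Williamson O-methylation of the chelated C2 phenol of ring A, in which a large excess of MeI in acetone (a poorly ionizing medium) should make intermolecular alkylation of the phenoxide faster than its intramolecular attack on ring B, and the hindered depside ester should resist the carbonate.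

Step 11
Reactants: 17 benzyl 4-[(2,4-dimethoxy-6-pentylbenzoyl)oxy]-2-methoxy-6-pentylbenzoate
Product: 18 planaic acid
Conditions: H2 (1 atm), 10% Pd/C, EtOAc, rt
Reagents that add atoms: none
Why: Catalytic hydrogenolysis of the benzylic C–O bond frees the carboxylic acid without base or nucleophile, so the aryl ester linkage and the methyl ethers should remain intact.

Compound list

1 | olivetol (5-pentylbenzene-1,3-diol) | CCCCCc1cc(O)cc(O)c1 | starting material
2 | magnesium chelate of olivetolic acid (magnesium 2-carboxylato-5-hydroxy-3-pentylphenolate) | CCCCCc1cc(O)cc([O-])c1C(=O)[O-].[Mg+2] | intermediate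
3 | olivetolic acid (2,4-dihydroxy-6-pentylbenzoic acid) | CCCCCc1cc(O)cc(O)c1C(=O)O | intermediate
4 | benzyl 2,4-dihydroxy-6-pentylbenzoate | CCCCCc1cc(O)cc(O)c1C(=O)OCc1ccccc1 | intermediate
5 | benzyl 2-hydroxy-6-pentyl-4-(prop-2-en-1-yloxy)benzoate | CCCCCc1cc(OCC=C)cc(O)c1C(=O)OCc1ccccc1 | intermediate
6 | benzyl 2-methoxy-6-pentyl-4-(prop-2-en-1-yloxy)benzoate | CCCCCc1cc(OCC=C)cc(OC)c1C(=O)OCc1ccccc1 | intermediate
7 | benzyl 4-hydroxy-2-methoxy-6-pentylbenzoate | CCCCCc1cc(O)cc(OC)c1C(=O)OCc1ccccc1 | intermediate
8 | oct-2-ynoic acid | CCCCCC#CC(=O)O | starting material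
9 | benzyl 2-methoxy-4-(oct-2-ynoyloxy)-6-pentylbenzoate | CCCCCC#CC(=O)Oc1cc(CCCCC)c(C(=O)OCc2ccccc2)c(OC)c1 | intermediate
10 | methyl acetoacetate | CC(=O)CC(=O)OC | starting material
11 | methyl (2E)-3-methoxybut-2-enoate | CO/C(C)=C/C(=O)OC | intermediate
12 | lithium (1E)-1,3-dimethoxybuta-1,3-dien-1-olate (O–Li cis to C3) | C=C(OC)/C=C(/OC)[O-].[Li+] | intermediate
13 | (1Z)-1,3-dimethoxy-1-(trimethylsilyloxy)buta-1,3-diene | C=C(OC)/C=C(/OC)O[Si](C)(C)C | intermediate
14 | benzyl 4-{[4,6-dimethoxy-2-pentyl-6-(trimethylsilyloxy)cyclohexa-1,4-diene-1-carbonyl]oxy}-2-methoxy-6-pentylbenzoate (racemic at the ketal carbon) | CCCCCC1=C(C(=O)Oc2cc(CCCCC)c(C(=O)OCc3ccccc3)c(OC)c2)C(OC)(O[Si](C)(C)C)C=C(OC)C1 | intermediate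
15 | benzyl 2-methoxy-4-{[4-methoxy-6-pentyl-2-(trimethylsilyloxy)benzoyl]oxy}-6-pentylbenzoate | CCCCCc1cc(OC(=O)c2c(CCCCC)cc(OC)cc2O[Si](C)(C)C)cc(OC)c1C(=O)OCc1ccccc1 | intermediate
16 | benzyl 4-[(2-hydroxy-4-methoxy-6-pentylbenzoyl)oxy]-2-methoxy-6-pentylbenzoate | CCCCCc1cc(OC(=O)c2c(CCCCC)cc(OC)cc2O)cc(OC)c1C(=O)OCc1ccccc1 | intermediate
17 | benzyl 4-[(2,4-dimethoxy-6-pentylbenzoyl)oxy]-2-methoxy-6-pentylbenzoate | CCCCCc1cc(OC(=O)c2c(CCCCC)cc(OC)cc2OC)cc(OC)c1C(=O)OCc1ccccc1 | intermediate
18 | planaic acid (4-[(2,4-dimethoxy-6-pentylbenzoyl)oxy]-2-methoxy-6-pentylbenzoic acid) | CCCCCc1cc(OC(=O)c2c(CCCCC)cc(OC)cc2OC)cc(OC)c1C(=O)O | target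

Step count and risks

Total step count: 11. Longest linear sequence: 9 steps (1 → 18 through steps 1–6, 9, 10 and 11); the diene branch (steps 7 and 8) has 2 steps.

Steps most likely to fail:

First, the cycloaddition of step 9. The β-pentyl ynoate may add so slowly that thermal oxygen-to-carbon silyl migration or adventitious hydrolysis consumes the diene first, or acyl attack on the activated aryl ester may compete. The fallback for step 9 abandons the benzannulation for a classical depside coupling; it sets out from 4 and 7 and comes back to the route at 17. Exhaustive O-methylation of 4 with MeI and K2CO3 in DMF at 60 °C would give benzyl 2,4-dimethoxy-6-pentylbenzoate F1 as the protected ring A unit. Hydrogenolysis over 10% Pd/C in EtOAc would free 2,4-dimethoxy-6-pentylbenzoic acid F2 from it. Treatment with trifluoroacetic anhydride in toluene at rt would convert the acid into 2,4-dimethoxy-6-pentylbenzoic trifluoroacetic anhydride F3 in the flask, a strongly activated acyl donor of the kind used to esterify 2,6-disubstituted electron-rich benzoic acids. This should acylate phenol 7 to give 17, after which the final hydrogenolysis follows.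

Second, the methylation of step 10. The ortho phenoxide of ring A may attack C4 of ring B, which lies para to the benzyl ester, in a Smiles rearrangement to a diaryl ether, or the depside may be cleaved, before the chelated, hindered phenol is alkylated. The fallback for step 10 moves the free phenol to a position from which it cannot rearrange; it sets out from 9 and comes back to the route at 17. Ynoate 9 would be heated in xylene with the known diene 1,1-dimethoxy-3-(trimethylsilyloxy)buta-1,3-diene F4 in place of 13; this diene would be made from 4,4-dimethoxybut-3-en-2-one with Me3SiCl, Et3N and catalytic ZnCl2. The same polarization should give the dimethyl ketal cycloadduct benzyl 4-{[6,6-dimethoxy-2-pentyl-4-(trimethylsilyloxy)cyclohexa-1,4-diene-1-carbonyl]oxy}-2-methoxy-6-pentylbenzoate F5 in the flask. Loss of methanol would give the aryl silyl ether benzyl 2-methoxy-4-{[2-methoxy-6-pentyl-4-(trimethylsilyloxy)benzoyl]oxy}-6-pentylbenzoate F6 as the aromatized intermediate. Acidic work-up would then give benzyl 4-[(4-hydroxy-2-methoxy-6-pentylbenzoyl)oxy]-2-methoxy-6-pentylbenzoate F7 in which ring A already carries its C2 methoxy group. The remaining para phenol is unchelated and cannot reach ring B, so MeI and K2CO3 in acetone at rt should methylate it to 17.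

Third, the carboxylation of step 1. Attack at the carbon between the two hydroxyls may compete with attack next to the pentyl chain, conversion may be incomplete, and the acid may decarboxylate during work-up. The fallback for step 1 introduces the carbon as an aldehyde; it sets out from 1 and comes back to the route at 6. Vilsmeier–Haack formylation with POCl3 and DMF at 0 °C → rt, which is reliably directed para to a hydroxyl, would give N-[(2,4-dihydroxy-6-pentylphenyl)methylidene]-N-methylmethanaminium chloride F8 as the primary product. Hydrolysis with aqueous NaOAc would give 2,4-dihydroxy-6-pentylbenzaldehyde F9 from this salt. Selective allylation of the unchelated phenol with allyl bromide and K2CO3 in acetone would give 2-hydroxy-6-pentyl-4-(prop-2-en-1-yloxy)benzaldehyde F10 as in the main route. Methylation with MeI and K2CO3 in DMF would give 2-methoxy-6-pentyl-4-(prop-2-en-1-yloxy)benzaldehyde F11 from it. Pinnick oxidation with NaClO2, NaH2PO4 and 2-methylbut-2-ene in t-BuOH–H2O would give 2-methoxy-6-pentyl-4-(prop-2-en-1-yloxy)benzoic acid F12 without touching the allyl ether. Carboxylate alkylation with BnBr and K2CO3 in DMF would then give 6.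

Further compounds

F1 | step 9 | benzyl 2,4-dimethoxy-6-pentylbenzoate | CCCCCc1cc(OC)cc(OC)c1C(=O)OCc1ccccc1
F2 | step 9 | 2,4-dimethoxy-6-pentylbenzoic acid | CCCCCc1cc(OC)cc(OC)c1C(=O)O
F3 | step 9 | 2,4-dimethoxy-6-pentylbenzoic trifluoroacetic anhydride | CCCCCc1cc(OC)cc(OC)c1C(=O)OC(=O)C(F)(F)F
F4 | step 10 | 1,1-dimethoxy-3-(trimethylsilyloxy)buta-1,3-diene | C=C(O[Si](C)(C)C)C=C(OC)OC
F5 | step 10 | benzyl 4-{[6,6-dimethoxy-2-pentyl-4-(trimethylsilyloxy)cyclohexa-1,4-diene-1-carbonyl]oxy}-2-methoxy-6-pentylbenzoate | CCCCCC1=C(C(=O)Oc2cc(CCCCC)c(C(=O)OCc3ccccc3)c(OC)c2)C(OC)(OC)C=C(O[Si](C)(C)C)C1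
F6 | step 10 | benzyl 2-methoxy-4-{[2-methoxy-6-pentyl-4-(trimethylsilyloxy)benzoyl]oxy}-6-pentylbenzoate | CCCCCc1cc(OC(=O)c2c(CCCCC)cc(O[Si](C)(C)C)cc2OC)cc(OC)c1C(=O)OCc1ccccc1
F7 | step 10 | benzyl 4-[(4-hydroxy-2-methoxy-6-pentylbenzoyl)oxy]-2-methoxy-6-pentylbenzoate | CCCCCc1cc(OC(=O)c2c(CCCCC)cc(O)cc2OC)cc(OC)c1C(=O)OCc1ccccc1
F8 | step 1 | N-[(2,4-dihydroxy-6-pentylphenyl)methylidene]-N-methylmethanaminium chloride | CCCCCc1cc(O)cc(O)c1C=[N+](C)C.[Cl-]
F9 | step 1 | 2,4-dihydroxy-6-pentylbenzaldehyde | CCCCCc1cc(O)cc(O)c1C=O
F10 | step 1 | 2-hydroxy-6-pentyl-4-(prop-2-en-1-yloxy)benzaldehyde | CCCCCc1cc(OCC=C)cc(O)c1C=O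
F11 | step 1 | 2-methoxy-6-pentyl-4-(prop-2-en-1-yloxy)benzaldehyde | CCCCCc1cc(OCC=C)cc(OC)c1C=O
F12 | step 1 | 2-methoxy-6-pentyl-4-(prop-2-en-1-yloxy)benzoic acid | CCCCCc1cc(OCC=C)cc(OC)c1C(=O)O
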